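The plan rests on cutting the pyranone ring at C4–C5 and O1–C2. Ring atoms C2, C3 and C4 form a malonyl unit whose middle atom C3 alone carries the p-menthene ring (bond C3–C3′). C5, C6, O1 and the styryl chain map onto benzalacetone. In a single operation the silyl dienol ether of benzalacetone is acylated first at carbon and then at oxygen by a terpenylmalonyl dichloride. This builds the whole heterocycle without touching C3′ or C4′. The precursor is 2-(p-menth-1-en-3-yl)malonyl dichloride. Its trans C3′/C4′ relationship is installed earlier, by capture of a limonene-derived allyl cation anti to the isopropyl group.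

Key step: step 7

Remark on the chemistry (primed locants = p-menthane numbering): the main tertiary allylic alcohol from oxygenation of p-menth-1-ene (often named trans-p-menth-2-en-1-ol because methyl and isopropyl are trans) has its hydroxyl on the same ring face as the isopropyl group, so any substitution with net retention (double-inversion palladium allylation, suprafacial Claisen rearrangement) would place the new carbon cis to isopropyl; the C3′–C bond is therefore made through the planar allyl cation, where the isopropyl group alone chooses the face and the carbinol configuration does not matter.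

Step 1
Reactants: 1 (S)-(−)-limonene
Product: 2 (S)-p-menth-1-ene [(4S)-1-methyl-4-(propan-2-yl)cyclohex-1-ene]
Conditions: H2 (1 atm), RhCl(PPh3)3 (1 mol %), toluene/EtOH, rt
Reagents that add atoms: none
Why: Chemoselective homogeneous hydrogenation with RhCl(PPh3)3 follows steric accessibility, so the 1,1-disubstituted isopropenyl group should be saturated while the trisubstituted ring alkene stays, and the catalyst isomerises alkenes little, so C4 is kept.

Step 2
Reactants: 2 (S)-p-menth-1-ene
Product: 4 (1R,4R)-p-menth-2-en-1-ol (OH cis to isopropyl), via allylic hydroperoxide 3 (not isolated)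
Conditions: O2, visible light, 5,10,15,20-tetraphenylporphyrin (cat.), CH2Cl2, 0 °C; then PPh3, 0 °C to rt; chromatography
Reagents that add atoms: oxygen, O=O
Why: In the suprafacial Schenck ene reaction singlet oxygen bonds to C1 while it takes the pseudoaxial C3 hydrogen on the same face, which is the face of the pseudoequatorial isopropyl group, so the main tertiary hydroperoxide should carry oxygen cis to isopropyl; PPh3 cleaves O–O with retention, the regioisomeric secondary alcohols are removed by chromatography, and the new C1 centre (like any C1 epimer carried along) is erased in step 3.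

Step 3
Reactants: 4 (1R,4R)-p-menth-2-en-1-ol; 5 1-(tert-butyldimethylsilyloxy)-1-methoxyethene
Product: 8 methyl 2-[(1R,6R)-3-methyl-6-(propan-2-yl)cyclohex-2-en-1-yl]acetate, via silyl ether 6 (not isolated), via allyl cation 7 (not isolated)
Conditions: 5 (2.5 equiv), tBuMe2SiOTf (10 mol %), CH2Cl2, −78 to 0 °C; Et3N, then aq. NaHCO3
Reagents that add atoms: none
Why: The first equivalent of 5 silylates the hydroxyl and the silyl triflate ionises 6 to the planar C1′–C2′–C3′ allyl cation 7, which the strongly nucleophilic ketene silyl acetal should capture faster than a proton is lost, at the less substituted terminus C3′ and on the face opposite to the C4′ isopropyl group (SN1-type Mukaiyama allylic alkylation, with the same steric control as in acid-catalysed terpenylation of resorcinols by p-menthenyl cations), which sets C3′ as R and trans to C4′ whatever the C1 configuration of 4.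

Step 4
Reactants: 8 methyl 2-[(1R,6R)-3-methyl-6-(propan-2-yl)cyclohex-2-en-1-yl]acetate
Product: 12 2-[(1R,6R)-3-methyl-6-(propan-2-yl)cyclohex-2-en-1-yl]propanedioic acid, via lithium enolate 9 (not isolated), via lithium half-ester salt 10 (not isolated), via dilithium malonate 11 (not isolated)
Conditions: LiN(iPr)2 (1.2 equiv), THF, −78 °C; CO2 (g), −78 °C to rt, purge; LiOH (8 equiv), MeOH/H2O, 60 °C; 1 M HCl, 0 °C, pH 2
Reagents that add atoms: carbon dioxide, O=C=O; lithium hydroxide, [Li+].[OH-]
Why: Carboxylation of an ester lithium enolate with CO2 is the standard entry to malonic half-esters, and saponification in the same flask keeps the first carboxyl group safe from decarboxylation as its salt until the cold acidification; the transient stereocentre at the malonate carbon vanishes once both groups are carboxyls, and C3′ and C4′ bear no acidic hydrogen.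

Step 5
Reactants: 12 2-[(1R,6R)-3-methyl-6-(propan-2-yl)cyclohex-2-en-1-yl]propanedioic acid
Product: 13 2-[(1R,6R)-3-methyl-6-(propan-2-yl)cyclohex-2-en-1-yl]propanedioyl dichloride
Conditions: (COCl)2 (2.5 equiv), DMF (cat.), CH2Cl2, 0 °C to rt, argon sweep; evaporate, use crude
Reagents that add atoms: oxalyl chloride, O=C(Cl)C(=O)Cl
Why: Acid chloride formation through the Vilsmeier-type chloroiminium salt releases only gases, so 13 is obtained by evaporation without the heating that would cause decarboxylation or loss of HCl to the ketene, and sweeping out HCl at low temperature should leave the trisubstituted alkene intact, as with other unsaturated terpenoid acids.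

Step 6
Reactants: 14 (E)-4-phenylbut-3-en-2-one (benzalacetone)
Product: 15 (E)-trimethyl[(4-phenylbuta-1,3-dien-2-yl)oxy]silane
Conditions: Me3SiOTf (1.1 equiv), Et3N (1.3 equiv), Et2O, 0 °C; pentane extraction
Reagents that add atoms: trimethylsilyl trifluoromethanesulfonate, C[Si](C)(C)OS(=O)(=O)C(F)(F)F
Why: Soft enolisation with O-silylation can take place only at the methyl group, the single enolisable position of 14, so one cross-conjugated 2-silyloxydiene should form with the E alkene unchanged.

Step 7
Reactants: 13 2-[(1R,6R)-3-methyl-6-(propan-2-yl)cyclohex-2-en-1-yl]propanedioyl dichloride; 15 (E)-trimethyl[(4-phenylbuta-1,3-dien-2-yl)oxy]silane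
Product: 17 4-hydroxy-3-[(1R,6R)-3-methyl-6-(propan-2-yl)cyclohex-2-en-1-yl]-6-[(E)-2-phenylethenyl]-2H-pyran-2-one (target), via dioxoacyl chloride 16 (not isolated)
Conditions: 13 in Et2O added to 15 (1.2 equiv) and 2,6-di-tert-butyl-4-methylpyridine (1.1 equiv), Et2O, −78 °C to rt; then H2O
Reagents that add atoms: none
Why: The terminal CH2 of the 2-silyloxydiene 15, the only carbon that receives the oxygen lone pair, attacks one COCl group of 13 (or the chlorocarbonyl ketene formed from it by loss of HCl), and expulsion of Me3SiCl creates the C4–C5 bond and the acyclic 3,5-dioxoacyl chloride 16. The styryl ketone of 16 enolises and its oxygen adds to the remaining COCl carbon in a 6-exo-trig addition–elimination that creates O1–C2 and closes the pyranone ring, after which tautomerisation to the 4-hydroxy-2-pyranone makes the sequence irreversible. The closest known reaction type is the [3+3] condensation of silyl enol ethers with malonyl dichlorides, 2-substituted ones included, to 4-hydroxy-2-pyranones. No stereocentre is formed; C3′ and C4′ carry no acidic hydrogen and lie outside the reacting π system, so their R,R configuration should pass through unchanged, as should the E alkene. The selectivity required is chemoselectivity, carbon acylation before oxygen acylation, and it is secured by the silyl cap of 15, which keeps the oxygen unreactive until the C–C bond has been made and the silyl group has left. The acid-sensitive C1′=C2′ alkene is shielded from the one equivalent of HCl by the hindered pyridine, which binds protons but is too crowded to attack an acyl chloride.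

Compound list
1 | (S)-(−)-limonene | CC1=CC[C@@H](C(C)=C)CC1 | starting material
2 | (S)-p-menth-1-ene | CC1=CC[C@@H](C(C)C)CC1 | intermediate
3 | (1R,4R)-p-menth-2-en-1-yl hydroperoxide (OOH cis to isopropyl) | C[C@]1(OO)C=C[C@@H](C(C)C)CC1 | intermediate
4 | (1R,4R)-p-menth-2-en-1-ol (OH cis to isopropyl) | C[C@]1(O)C=C[C@@H](C(C)C)CC1 | intermediate
5 | 1-(tert-butyldimethylsilyloxy)-1-methoxyethene | C=C(OC)O[Si](C)(C)C(C)(C)C | starting material
6 | tert-butyldimethylsilyl ether of 4 | C[C@]1(O[Si](C)(C)C(C)(C)C)C=C[C@@H](C(C)C)CC1 | intermediate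
7 | p-menth-1-en-3-yl allyl cation (charge shared by C1′ and C3′, C4′ as in 4) | C[C+]1C=C[C@@H](C(C)C)CC1 | intermediate
8 | methyl 2-[(1R,6R)-3-methyl-6-(propan-2-yl)cyclohex-2-en-1-yl]acetate (side chain trans to isopropyl) | CC1=C[C@H](CC(=O)OC)[C@@H](C(C)C)CC1 | intermediate
9 | lithium enolate of 8 (enolate geometry immaterial) | CC1=C[C@H](C=C([O-])OC)[C@@H](C(C)C)CC1.[Li+] | intermediate
10 | lithium 3-methoxy-3-oxo-2-[(1R,6R)-3-methyl-6-(propan-2-yl)cyclohex-2-en-1-yl]propanoate (malonate carbon undefined) | CC1=C[C@H](C(C(=O)OC)C(=O)[O-])[C@@H](C(C)C)CC1.[Li+] | intermediate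
11 | dilithium 2-[(1R,6R)-3-methyl-6-(propan-2-yl)cyclohex-2-en-1-yl]propanedioate | CC1=C[C@H](C(C(=O)[O-])C(=O)[O-])[C@@H](C(C)C)CC1.[Li+].[Li+] | intermediate
12 | 2-[(1R,6R)-3-methyl-6-(propan-2-yl)cyclohex-2-en-1-yl]propanedioic acid | CC1=C[C@H](C(C(=O)O)C(=O)O)[C@@H](C(C)C)CC1 | intermediate
13 | 2-[(1R,6R)-3-methyl-6-(propan-2-yl)cyclohex-2-en-1-yl]propanedioyl dichloride | CC1=C[C@H](C(C(=O)Cl)C(=O)Cl)[C@@H](C(C)C)CC1 | intermediate
14 | (E)-4-phenylbut-3-en-2-one | CC(=O)/C=C/c1ccccc1 | starting material
15 | (E)-trimethyl[(4-phenylbuta-1,3-dien-2-yl)oxy]silane | C=C(O[Si](C)(C)C)/C=C/c1ccccc1 | intermediate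
16 | (6E)-2-[(1R,6R)-3-methyl-6-(propan-2-yl)cyclohex-2-en-1-yl]-3,5-dioxo-7-phenylhept-6-enoyl chloride (C2 of the chain undefined, lost on enolisation) | CC1=C[C@H](C(C(=O)Cl)C(=O)CC(=O)/C=C/c2ccccc2)[C@@H](C(C)C)CC1 | intermediate
17 | 4-hydroxy-3-[(1R,6R)-3-methyl-6-(propan-2-yl)cyclohex-2-en-1-yl]-6-[(E)-2-phenylethenyl]-2H-pyran-2-one | CC1=C[C@H](c2c(O)cc(/C=C/c3ccccc3)oc2=O)[C@@H](C(C)C)CC1 | target

Total steps: 7. Longest linear sequence: 6 (steps 1, 2, 3, 4, 5 and 7).

Steps most likely to fail

**Step 7.**
- What may go wrong: carbon acylation at the crowded acyl chloride may be slow. Premature desilylation followed by oxygen acylation, cycloaddition of the derived ketene to the silyloxydiene, or addition of HCl to the ring alkene could then take over.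
- Fallback (sets out from 15 and 4, returns at 17): the annulation is run on unhindered parent malonyl dichloride, where this condensation is best established. Reaction of 15 with ClC(O)CH2C(O)Cl in Et2O at −78 °C gives, through (6E)-3,5-dioxo-7-phenylhept-6-enoyl chloride F1, 4-hydroxy-6-[(E)-2-phenylethenyl]-2H-pyran-2-one F2. F2 is then alkylated at its nucleophilic C3 with alcohol 4 under BF3·OEt2 catalysis in CH2Cl2 at −10 °C. Cation 7 is again attacked anti to isopropyl (Friedel–Crafts-type terpenylation of a vinylogous acid), which gives 17 directly.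

**Step 3.**
- What may go wrong: proton loss from the allyl cation, attack at the tertiary terminus or an incomplete facial bias may erode the coupling.
- Fallback (sets out from 4, returns at 11): a stereospecific Tsuji–Trost alkylation replaces the cationic coupling.
  - Oxidative allylic transposition of 4 with [C5H5NH][CrO3Cl] buffered by NaOAc in CH2Cl2 (Babler–Dauben oxidation) gives (R)-piperitone F3.
  - LiAlH4 in Et2O at −78 °C delivers hydride axially and should give mainly the pseudoequatorial alcohol (1R,6R)-trans-piperitol F4, from which the cis epimer is separated.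
  - ClCO2Me and pyridine give (1R,6R)-trans-piperityl methyl carbonate F5, whose leaving group lies on the ring face opposite to isopropyl.
  - Pd(PPh3)4 and dimethyl malonate in THF at 50 °C then substitute at C3′ with double inversion, that is net retention, to give dimethyl 2-[(1R,6R)-3-methyl-6-(propan-2-yl)cyclohex-2-en-1-yl]propanedioate F6.
  - LiOH in aqueous MeOH/THF converts F6 into 11.

**Step 2.**
- What may go wrong: hydrogen abstraction from three different allylic positions scatters the material over regioisomeric hydroperoxides and makes the separation laborious.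
- Fallback (sets out from 2, returns at 4):
  - mCPBA in CH2Cl2 gives the epoxide with oxygen cis to isopropyl, (1R,2S,4S)-1,2-epoxy-p-menthane F7, beside its diastereomer (1S,2R,4S)-1,2-epoxy-p-menthane F8.
  - PhSeNa (from (PhSe)2 and NaBH4 in EtOH) should readily open only F7, at the secondary C2 in the trans-diaxial sense (Fürst–Plattner rule), to (1R,2R,4S)-2-(phenylselanyl)-p-menthan-1-ol F9. F8 is left behind and removed.
  - H2O2 oxidises F9 to (1R,2R,4S)-2-(phenylseleninyl)-p-menthan-1-ol F10, whose syn elimination can run only towards C3 and gives 4 as a single regio- and stereoisomer.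

Further compounds
F1 | step 7 | (6E)-3,5-dioxo-7-phenylhept-6-enoyl chloride | O=C(Cl)CC(=O)CC(=O)/C=C/c1ccccc1
F2 | step 7 | 4-hydroxy-6-[(E)-2-phenylethenyl]-2H-pyran-2-one | O=c1cc(O)cc(/C=C/c2ccccc2)o1
F3 | step 3 | (R)-piperitone [(6R)-3-methyl-6-(propan-2-yl)cyclohex-2-en-1-one] | CC1=CC(=O)[C@@H](C(C)C)CC1
F4 | step 3 | (1R,6R)-trans-piperitol [(1R,6R)-3-methyl-6-(propan-2-yl)cyclohex-2-en-1-ol] | CC1=C[C@H](O)[C@@H](C(C)C)CC1
F5 | step 3 | (1R,6R)-trans-piperityl methyl carbonate | CC1=C[C@H](OC(=O)OC)[C@@H](C(C)C)CC1
F6 | step 3 | dimethyl 2-[(1R,6R)-3-methyl-6-(propan-2-yl)cyclohex-2-en-1-yl]propanedioate | CC1=C[C@H](C(C(=O)OC)C(=O)OC)[C@@H](C(C)C)CC1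
F7 | step 2 | (1R,2S,4S)-1,2-epoxy-p-menthane (oxygen cis to isopropyl) | CC(C)[C@H]1CC[C@@]2(C)O[C@H]2C1
F8 | step 2 | (1S,2R,4S)-1,2-epoxy-p-menthane (oxygen trans to isopropyl) | CC(C)[C@H]1CC[C@]2(C)O[C@@H]2C1
F9 | step 2 | (1R,2R,4S)-2-(phenylselanyl)-p-menthan-1-ol | CC(C)[C@H]1CC[C@@](C)(O)[C@H]([Se]c2ccccc2)C1
F10 | step 2 | (1R,2R,4S)-2-(phenylseleninyl)-p-menthan-1-ol (selenium configuration undefined) | CC(C)[C@H]1CC[C@@](C)(O)[C@H]([Se](=O)c2ccccc2)C1
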